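**Plan**

1. Retrosynthetic cuts: the O1–acyl ester bond; both aldehydes back to a diol, and that to a 1β,11-γ-lactone plus a C12 ester (C8–C12 from CO); then C9–C10 and C8–C9 together, so that ring B comes from a five-membered ring; then C6=C7 (metathesis); then C5–C6 and C10–C8 (conjugate addition/aldol on 2,4,4-trimethylcyclohex-2-enone).
2. Enabling feature: O1 (1β on C1) and C11 (on C9) are peri across the quaternary C10, so they can be tied as a γ-lactone. A diazoacetate on O1 can therefore reach the C8 ketone of a cyclopentanone ring (C5, C6, C7, C8, C10); a shift of C10 from C8 to the diazo carbon (C9) turns that ring into six-membered ring B while the lactone forms.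
3. Forward order: ring A is bought; the five-membered ring is closed by metathesis; ring B arises by the one-carbon expansion; the temporary lactone is opened by hydride; esterification, oxidation and desilylation come last.
4. Stereochemistry: C5 from one Cu-catalysed asymmetric conjugate addition; C10 by anti trapping of the enolate; C1 by axial hydride delivery; C9 by the O1–C11 tether (stereospecific shift, then α-face protonation of the lactone dienolate); the E-enoate comes with p-coumaric acid.

Key step: step 7

Assumption: drimane numbering (ring atoms C1–C10, C11 on C9, C12 on C8, C15 on C10; β = face of C15) is used for every intermediate, the hydrindanes keeping these atom numbers while C9 is still absent; 2,4,4-trimethylcyclohex-2-en-1-one is taken as a commercial compound.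

Step 1
Reactants: 1 2,4,4-trimethylcyclohex-2-en-1-one; 2 vinylmagnesium bromide; 3 acrolein
Product: 5 (2S,3S)-2-(1-hydroxyprop-2-en-1-yl)-2,4,4-trimethyl-3-vinylcyclohexan-1-one (both carbinol epimers), via magnesium enolate 4 (not isolated)
Conditions: 2 (1.3 equiv), Cu(OTf)2 (3 mol %), chiral imidazolinium (NHC) salt (4 mol %, enantiomer that gives 3S), Et2O, −30 °C; then 3 (1.5 equiv), −78 °C; aq NH4Cl
Reagents that add atoms: none
Why: Copper/NHC-catalysed asymmetric conjugate addition of a Grignard reagent to an α-substituted cyclic enone with aldol trapping (three-component coupling): the chiral copper–vinyl species selects the enone face and sets C5, and acrolein should add to the tetrasubstituted enolate anti to the new vinyl group, which sets C10 with C8 trans to C6; the carbinol centre is erased in step 4.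

Step 2
Reactants: 5 (2S,3S)-2-(1-hydroxyprop-2-en-1-yl)-2,4,4-trimethyl-3-vinylcyclohexan-1-one
Product: 6 (3aS,7aS)-3-hydroxy-3a,7,7-trimethyl-3,3a,5,6,7,7a-hexahydro-4H-inden-4-one (trans-fused; C3 epimers)
Conditions: second-generation Ru-benzylidene (NHC) metathesis catalyst (3 mol %), CH2Cl2 (0.01 M), 40 °C
Reagents that add atoms: none
Why: Ring-closing metathesis of a 1,6-diene: the trans-disposed vinyl and 1-hydroxyallyl groups should close to the trans-fused cyclopentene (C6=C7) with loss of ethylene, and no stereocentre is touched.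

Step 3
Reactants: 6 (3aS,7aS)-3-hydroxy-3a,7,7-trimethyl-3,3a,5,6,7,7a-hexahydro-4H-inden-4-one
Product: 7 (3aR,4R,7aS)-3a,7,7-trimethyl-3a,4,5,6,7,7a-hexahydro-3H-indene-3,4-diol (C3 epimers)
Conditions: NaBH4, MeOH, −20 °C
Reagents that add atoms: none
Why: Borohydride reduction of the only ketone: axial hydride attack from the α face, anti to the axial angular methyl on C10, should give the equatorial 1β-alcohol (cis to the methyl).

Step 4
Reactants: 7 (3aR,4R,7aS)-3a,7,7-trimethyl-3a,4,5,6,7,7a-hexahydro-3H-indene-3,4-diol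
Product: 8 (3aS,7R,7aR)-7-hydroxy-4,4,7a-trimethyl-3a,4,5,6,7,7a-hexahydro-1H-inden-1-one
Conditions: activated MnO2 (15 equiv), CH2Cl2, rt
Reagents that add atoms: none
Why: Chemoselective MnO2 oxidation of the allylic C8 alcohol (either epimer) beside the saturated, neopentyl 1β-hydroxyl; the neutral medium avoids retro-aldol cleavage and γ-epimerisation at C5.

Step 5
Reactants: 8 (3aS,7R,7aR)-7-hydroxy-4,4,7a-trimethyl-3a,4,5,6,7,7a-hexahydro-1H-inden-1-one
Product: 9 (3aS,7R,7aR)-7-hydroxy-4,4,7a-trimethyloctahydro-1H-inden-1-one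
Conditions: H2 (1 atm), 10% Pd/C, EtOAc, rt
Reagents that add atoms: none
Why: Heterogeneous hydrogenation of the enone C6=C7 bond; no stereocentre is formed and the trans ring fusion is already fixed.

Step 6
Reactants: 9 (3aS,7R,7aR)-7-hydroxy-4,4,7a-trimethyloctahydro-1H-inden-1-one
Product: 11 (3aR,4R,7aS)-3a,7,7-trimethyl-3-oxooctahydro-1H-inden-4-yl 2-diazoacetate, via tosylhydrazone ester 10 (not isolated)
Conditions: glyoxylic acid chloride p-toluenesulfonylhydrazone (1.5 equiv), N,N-dimethylaniline, CH2Cl2, 0 °C; then Et3N (3 equiv), 0 °C to rt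
Reagents that add atoms: glyoxylic acid chloride p-toluenesulfonylhydrazone, Cc1ccc(cc1)S(=O)(=O)NN=CC(Cl)=O
Why: Diazoacetylation of an alcohol through its glyoxylate tosylhydrazone ester, which loses p-toluenesulfinate with amine base (Bamford–Stevens-type fragmentation); O-acylation also blocks retro-aldol opening of the β-hydroxy ketone.

Step 7
Reactants: 11 (3aR,4R,7aS)-3a,7,7-trimethyl-3-oxooctahydro-1H-inden-4-yl 2-diazoacetate
Product: 13 8-oxo-12-nordriman-11,1β-olide (5αH,9αH), via diazonium betaine 12 (not isolated)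
Conditions: BF3·OEt2 (1.2 equiv), CH2Cl2, −78 to −20 °C; aq NaHCO3
Reagents that add atoms: none
Why: Proposed new method: BF3 activates the C8 ketone of the cyclopentanone (C5, C6, C7, C8, C10) and the diazo carbon, held on O1 by the ester tether, should add to its α face in a 6-exo-trig closure to the β-oxido diazonium δ-lactone 12; C10 then shifts from C8 to the diazonium carbon (now C9) anti to the leaving N2, which in one event enlarges the carbocycle to cyclohexanone ring B (one-carbon expansion by 1,2-alkyl shift) and contracts the δ-lactone to the 1β,11-γ-lactone. The closest known reaction types are the Lewis-acid homologation of cycloalkanones with diazoacetates between separate partners (Tiffeneau–Demjanov/Büchner–Curtius–Schlotterbeck manifold) and, for the addition geometry, the intramolecular Reformatsky/aldol closure of β-acyloxy ketones to δ-lactones. The event is possible only because O1 (1β, equatorial) and C11 on C9 are peri across the quaternary C10: the bonds C1–O1 and C9–C11 are parallel and about 2.5 Å apart, like a 1,3-diaxial pair, so the γ-lactone can bridge them with the chair–chair trans-decalin intact. The new stereocentre C9 is controlled by the tether and the stereospecific shift (retention at C10, inversion at C9), so C11 ends β and H-9 α; as H-9 lies between two carbonyls, any C9 epimer should equilibrate to this chair-compatible lactone. The step needs α-face addition and migration of C10 rather than C7: the angular methyl shields the β face, a δ-lactone with a planar ester should close only as the boat that the α-adduct allows, and in that adduct the diazonium group pointing away from the α-axial H-1 and H-5 is antiperiplanar to C8–C10 while C7 is gauche, C10 also being the more electron-rich migrating carbon. Coordination of the oxido group to boron should suppress closure to a glycidic lactone.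

Step 8
Reactants: 13 8-oxo-12-nordriman-11,1β-olide
Product: 14 8-(trifluoromethanesulfonyloxy)-12-nordrim-8-en-11,1β-olide
Conditions: Tf2O (1.2 equiv), i-Pr2NEt (1.5 equiv), CH2Cl2, −78 to 0 °C
Reagents that add atoms: trifluoromethanesulfonic anhydride, O=S(=O)(OS(=O)(=O)C(F)(F)F)C(F)(F)F
Why: Enol triflate formation from a β-keto lactone: enolisation can go only toward the doubly activated C9, and O-sulfonylation of the ketone enol gives the β-triflyloxy enoate (C9 is reset in step 10).

Step 9
Reactants: 14 8-(trifluoromethanesulfonyloxy)-12-nordrim-8-en-11,1β-olide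
Product: 15 methyl drim-8-en-11,1β-olid-12-oate
Conditions: Pd(OAc)2 (5 mol %), dppf (6 mol %), CO (1 atm), MeOH (10 equiv), Et3N (2 equiv), DMF, 60 °C
Reagents that add atoms: carbon monoxide, [C-]#[O+]; methanol, CO
Why: Palladium-catalysed methoxycarbonylation of an electron-poor vinyl triflate (oxidative addition, CO insertion, methanolysis) installs C12 at the ester level on C8.

Step 10
Reactants: 15 methyl drim-8-en-11,1β-olid-12-oate
Product: 17 methyl drim-7-en-11,1β-olid-12-oate (9αH), via lithium dienolate 16 (not isolated)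
Conditions: LDA (1.1 equiv), THF–DMPU, −78 °C; then AcOH (2 equiv) in THF, −78 °C
Reagents that add atoms: none
Why: Deconjugative kinetic α-protonation of an extended enolate: γ-deprotonation at C7 gives the lactone dienolate, which should be protonated at C9 from the α face (anti to the axial C15 methyl, and the only face that keeps the 1β,11-lactone on a chair ring B), which sets C9 and moves the alkene to C7=C8 in conjugation with the C12 ester.

Step 11
Reactants: 17 methyl drim-7-en-11,1β-olid-12-oate
Product: 18 drim-7-ene-1β,11,12-triol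
Conditions: LiAlH4 (3 equiv), Et2O, 0 °C; Rochelle salt work-up
Reagents that add atoms: none
Why: Hydride reduction of the lactone and the conjugated ester to primary alcohols frees O1 and removes the temporary ring; C9 is no longer adjacent to a carbonyl after this step.

Step 12
Reactants: 18 drim-7-ene-1β,11,12-triol
Product: 19 11,12-bis(triethylsilyloxy)drim-7-en-1β-ol
Conditions: TESCl (2.1 equiv), imidazole (3 equiv), CH2Cl2, −40 to 0 °C
Reagents that add atoms: chlorotriethylsilane, CC[Si](Cl)(CC)CC
Why: Selective silylation of the two primary hydroxyls; the secondary 1β-hydroxyl next to the quaternary C10 should react far more slowly at low temperature.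

Step 13
Reactants: 20 p-coumaric acid
Product: 22 (E)-3-[4-(tert-butyldimethylsilyloxy)phenyl]prop-2-enoic acid, via bis-silyl derivative 21 (not isolated)
Conditions: TBSCl (2.3 equiv), imidazole (4 equiv), DMF, rt; then K2CO3 (cat.), THF–MeOH–H2O, 0 °C; citric acid
Reagents that add atoms: tert-butyldimethylsilyl chloride, CC(C)(C)[Si](C)(C)Cl
Why: Silylation of phenol and acid followed by selective hydrolysis of the labile silyl ester leaves the aryl silyl ether; the E-alkene is untouched.

Step 14
Reactants: 19 11,12-bis(triethylsilyloxy)drim-7-en-1β-ol; 22 (E)-3-[4-(tert-butyldimethylsilyloxy)phenyl]prop-2-enoic acid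
Product: 24 11,12-bis(triethylsilyloxy)drim-7-en-1β-yl (E)-3-[4-(tert-butyldimethylsilyloxy)phenyl]prop-2-enoate, via mixed anhydride 23 (not isolated)
Conditions: 22 (1.5 equiv), 2,4,6-trichlorobenzoyl chloride (1.5 equiv), Et3N (2 equiv), THF, rt; then 19, DMAP (2 equiv), toluene, 40 °C
Reagents that add atoms: none
Why: Yamaguchi esterification: the mixed anhydride transfers the cinnamoyl group through an acylpyridinium ion to the hindered secondary alcohol, with retention at C1 and of the E geometry.

Step 15
Reactants: 24 11,12-bis(triethylsilyloxy)drim-7-en-1β-yl (E)-3-[4-(tert-butyldimethylsilyloxy)phenyl]prop-2-enoate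
Product: 25 11,12-dioxodrim-7-en-1β-yl (E)-3-[4-(tert-butyldimethylsilyloxy)phenyl]prop-2-enoate
Conditions: (COCl)2 (5 equiv), DMSO (10 equiv), CH2Cl2, −78 °C; 24, −78 to −35 °C; i-Pr2NEt (12 equiv), −78 to −20 °C; pH 7 buffer
Reagents that add atoms: none
Why: Swern oxidation applied directly to primary triethylsilyl ethers: both silyl ethers are converted to alkoxysulfonium salts before base is added, so no lactol or lactone can form from a half-oxidised 1,4-diol; the aryl silyl ether and the enoate are inert, and hindered base at low temperature should preserve C9.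

Step 16
Reactants: 25 11,12-dioxodrim-7-en-1β-yl (E)-3-[4-(tert-butyldimethylsilyloxy)phenyl]prop-2-enoate
Product: 26 (1R,5S,9R,10S)-11,12-dioxodrim-7-en-1-yl (E)-3-(4-hydroxyphenyl)prop-2-enoate (target)
Conditions: HF·pyridine, pyridine, THF, 0 °C
Reagents that add atoms: none
Why: Fluoride cleavage of the aryl silyl ether under buffered, non-basic conditions; the dialdehyde, the ester and the epimerisable C9 should survive.

**Compound list**

1 | 2,4,4-trimethylcyclohex-2-en-1-one | CC1=CC(C)(C)CCC1=O | starting material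
2 | vinylmagnesium bromide | C=C[Mg]Br | starting material
3 | acrolein | C=CC=O | starting material
4 | bromomagnesium (3S)-2,4,4-trimethyl-3-vinylcyclohex-1-en-1-olate | CC1(C)CCC(O[Mg]Br)=C(C)[C@H]1C=C | intermediate
5 | (2S,3S)-2-(1-hydroxyprop-2-en-1-yl)-2,4,4-trimethyl-3-vinylcyclohexan-1-one (carbinol epimers) | CC1(C)CCC(=O)[C@](C)(C(O)C=C)[C@H]1C=C | intermediate
6 | (3aS,7aS)-3-hydroxy-3a,7,7-trimethyl-3,3a,5,6,7,7a-hexahydro-4H-inden-4-one (C3 epimers) | CC1(C)CCC(=O)[C@]2(C)C(O)C=C[C@@H]12 | intermediate
7 | (3aR,4R,7aS)-3a,7,7-trimethyl-3a,4,5,6,7,7a-hexahydro-3H-indene-3,4-diol (C3 epimers) | CC1(C)CC[C@@H](O)[C@]2(C)C(O)C=C[C@@H]12 | intermediate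
8 | (3aS,7R,7aR)-7-hydroxy-4,4,7a-trimethyl-3a,4,5,6,7,7a-hexahydro-1H-inden-1-one | CC1(C)CC[C@@H](O)[C@]2(C)C(=O)C=C[C@@H]12 | intermediate
9 | (3aS,7R,7aR)-7-hydroxy-4,4,7a-trimethyloctahydro-1H-inden-1-one | CC1(C)CC[C@@H](O)[C@]2(C)C(=O)CC[C@@H]12 | intermediate
10 | (3aR,4R,7aS)-3a,7,7-trimethyl-3-oxooctahydro-1H-inden-4-yl 2-(2-tosylhydrazinylidene)acetate | CC1(C)CC[C@@H](OC(=O)C=NNS(=O)(=O)c3ccc(C)cc3)[C@]2(C)C(=O)CC[C@@H]12 | intermediate
11 | (3aR,4R,7aS)-3a,7,7-trimethyl-3-oxooctahydro-1H-inden-4-yl 2-diazoacetate | CC1(C)CC[C@@H](OC(=O)C=[N+]=[N-])[C@]2(C)C(=O)CC[C@@H]12 | intermediate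
12 | BF3-bound β-oxido diazonium δ-lactone (C9 bonded to the α face of C8, diazonium anti to C8–C10) | CC1(C)CC[C@H]2OC(=O)[C@@H]([N+]#N)[C@]3(O[B-](F)(F)F)CC[C@@H]1[C@]23C | intermediate
13 | 8-oxo-12-nordriman-11,1β-olide (5αH,9αH) | CC1(C)CC[C@H]2OC(=O)[C@H]3C(=O)CC[C@@H]1[C@]23C | intermediate
14 | 8-(trifluoromethanesulfonyloxy)-12-nordrim-8-en-11,1β-olide | CC1(C)CC[C@H]2OC(=O)C3=C(OS(=O)(=O)C(F)(F)F)CC[C@@H]1[C@]23C | intermediate
15 | methyl drim-8-en-11,1β-olid-12-oate | CC1(C)CC[C@H]2OC(=O)C3=C(C(=O)OC)CC[C@@H]1[C@]23C | intermediate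
16 | lithium dienolate of 15 (C11–OLi, C9=C11, C7=C8) | CC1(C)CC[C@H]2OC(O[Li])=C3C(C(=O)OC)=CC[C@@H]1[C@]23C | intermediate
17 | methyl drim-7-en-11,1β-olid-12-oate (9αH) | CC1(C)CC[C@H]2OC(=O)[C@H]3C(C(=O)OC)=CC[C@@H]1[C@]23C | intermediate
18 | drim-7-ene-1β,11,12-triol | CC1(C)CC[C@@H](O)[C@]2(C)[C@@H](CO)C(CO)=CC[C@@H]12 | intermediate
19 | 11,12-bis(triethylsilyloxy)drim-7-en-1β-ol | CC1(C)CC[C@@H](O)[C@]2(C)[C@@H](CO[Si](CC)(CC)CC)C(CO[Si](CC)(CC)CC)=CC[C@@H]12 | intermediate
20 | p-coumaric acid, (E)-3-(4-hydroxyphenyl)prop-2-enoic acid | OC(=O)/C=C/c1ccc(O)cc1 | starting material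
21 | tert-butyldimethylsilyl (E)-3-[4-(tert-butyldimethylsilyloxy)phenyl]prop-2-enoate | CC(C)(C)[Si](C)(C)OC(=O)/C=C/c1ccc(O[Si](C)(C)C(C)(C)C)cc1 | intermediate
22 | (E)-3-[4-(tert-butyldimethylsilyloxy)phenyl]prop-2-enoic acid | OC(=O)/C=C/c1ccc(O[Si](C)(C)C(C)(C)C)cc1 | intermediate
23 | mixed anhydride of 22 and 2,4,6-trichlorobenzoic acid | O=C(/C=C/c1ccc(O[Si](C)(C)C(C)(C)C)cc1)OC(=O)c1c(Cl)cc(Cl)cc1Cl | intermediate
24 | 11,12-bis(triethylsilyloxy)drim-7-en-1β-yl (E)-3-[4-(tert-butyldimethylsilyloxy)phenyl]prop-2-enoate | CC1(C)CC[C@@H](OC(=O)/C=C/c3ccc(O[Si](C)(C)C(C)(C)C)cc3)[C@]2(C)[C@@H](CO[Si](CC)(CC)CC)C(CO[Si](CC)(CC)CC)=CC[C@@H]12 | intermediate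
25 | 11,12-dioxodrim-7-en-1β-yl (E)-3-[4-(tert-butyldimethylsilyloxy)phenyl]prop-2-enoate | CC1(C)CC[C@@H](OC(=O)/C=C/c3ccc(O[Si](C)(C)C(C)(C)C)cc3)[C@]2(C)[C@@H](C=O)C(C=O)=CC[C@@H]12 | intermediate
26 | (1R,5S,9R,10S)-11,12-dioxodrim-7-en-1-yl (E)-3-(4-hydroxyphenyl)prop-2-enoate, 1β-(E)-p-coumaroyloxypolygodial | CC1(C)CC[C@@H](OC(=O)/C=C/c2ccc(O)cc2)[C@]2(C)[C@@H](C=O)C(C=O)=CC[C@@H]12 | target

**Summary**

Total step count: 16. Longest linear sequence: 15 (steps 1–12 and 14–16; step 13 is the side branch).

Steps most likely to fail: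

1. Step 7. The tethered addition may take the wrong carbonyl face, C7 may migrate in place of C10, or the betaine may collapse to a glycidic lactone. The fallback uses known chemistry, sets out from 9 and comes back at 15. Intermolecular BF3·OEt2-promoted homologation of 9 with methyl diazoacetate (CH2Cl2, 0 °C) should proceed with migration of the less substituted C7, the usual course for α-quaternary cycloalkanones. The old carbonyl carbon becomes C9 and the inserted carbon becomes C8 carrying C12, which gives methyl 1β-hydroxy-9-oxo-11-nordriman-12-oate F1. Selective deprotonation of the β-keto ester (NaH, 1 equiv) and PhNTf2 give methyl 1β-hydroxy-9-(trifluoromethanesulfonyloxy)-11-nordrim-8-en-12-oate F2. Palladium-catalysed carbonylative lactonisation (Pd(PPh3)4, CO, Et3N, DMF, 60 °C), in which the 1β-hydroxyl captures the acyl-palladium at C9, closes the 1β,11-lactone and delivers 15.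

2. Step 1. Copper-catalysed vinyl transfer to the hindered, α-substituted enone may be sluggish or poorly face-selective, and 1,2-addition may compete. The fallback separates the two bond formations, sets out from 1 and comes back at 5. Rhodium(I)/chiral diene-catalysed Hayashi–Miyaura 1,4-addition of potassium vinyltrifluoroborate gives (3R)-2,4,4-trimethyl-3-vinylcyclohexan-1-one F3 (C2 epimers). Thermodynamic silylation (TMSCl, NaI, Et3N, MeCN) gives the tetrasubstituted enol ether trimethyl{[(3S)-2,4,4-trimethyl-3-vinylcyclohex-1-en-1-yl]oxy}silane F4. A Mukaiyama aldol with acrolein 3 (TiCl4, CH2Cl2, −78 °C), anti to the vinyl group, gives 5.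

3. Step 14. Acylation of the neopentyl 1β-hydroxyl, crowded by the peri CH2OTES group, may be slow, and the silyl group may migrate from O11 to O1 under the basic conditions. The fallback builds the enoate after the acylation, sets out from 19 and comes back at 24. Esterification with the small diethylphosphonoacetic acid (DCC, DMAP cat., CH2Cl2) gives 11,12-bis(triethylsilyloxy)drim-7-en-1β-yl 2-(diethoxyphosphoryl)acetate F5. Horner–Wadsworth–Emmons olefination under Masamune–Roush conditions (LiCl, DBU, MeCN) with 4-(tert-butyldimethylsilyloxy)benzaldehyde gives the E-enoate 24.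

**Further compounds**

F1 | step 7 | methyl 1β-hydroxy-9-oxo-11-nordriman-12-oate (C8 epimers) | CC1(C)CC[C@@H](O)[C@]2(C)C(=O)C(C(=O)OC)CC[C@@H]12
F2 | step 7 | methyl 1β-hydroxy-9-(trifluoromethanesulfonyloxy)-11-nordrim-8-en-12-oate | CC1(C)CC[C@@H](O)[C@]2(C)C(OS(=O)(=O)C(F)(F)F)=C(C(=O)OC)CC[C@@H]12
F3 | step 1 | (3R)-2,4,4-trimethyl-3-vinylcyclohexan-1-one (C2 epimers) | CC1(C)CCC(=O)C(C)[C@H]1C=C
F4 | step 1 | trimethyl{[(3S)-2,4,4-trimethyl-3-vinylcyclohex-1-en-1-yl]oxy}silane | CC1(C)CCC(O[Si](C)(C)C)=C(C)[C@H]1C=C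
F5 | step 14 | 11,12-bis(triethylsilyloxy)drim-7-en-1β-yl 2-(diethoxyphosphoryl)acetate | CC1(C)CC[C@@H](OC(=O)CP(=O)(OCC)OCC)[C@]2(C)[C@@H](CO[Si](CC)(CC)CC)C(CO[Si](CC)(CC)CC)=CC[C@@H]12
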